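## Retrosynthetic overview

1. Target 28 ← hydrogenolysis of bis-benzyl ether 27 ← trans-selective alkylation of the enolate of (R)-lactone 17 (23 non-H atoms) with benzylic bromide 25 (18 non-H atoms). This late union sets C3.
2. Lactone 17 ← hydroxy ester 16 ← Evans alkylation of succinate imide 13 with benzylic bromide 9, which sets C4.
3. Bromides 9 and 25 both come from catechol 1. Bromination goes para to the free OH, so the order of O-benzylation and O-methylation decides the isovanillyl or vanillyl pattern. Imide 13 comes from succinic anhydride 10.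
4. Ring formation: the butyrolactone is the only ring made (step 11). It is closed before the final fragment coupling (step 18), and both arene rings are carried through intact.

Assumption: (R)-4-benzyl-1,3-oxazolidin-2-one is used as a recoverable chiral auxiliary, so it is treated as a reagent (attached in step 8, cleaved in step 10) and is not numbered.

## Route

### Fragment A: 3-(benzyloxy)-4-methoxybenzyl bromide 9

**Step 1**
Reactants: 1 catechol (benzene-1,2-diol)
Product: 2 2-(benzyloxy)phenol
Conditions: BnBr (1 equiv), catechol (2 equiv), K2CO3, acetone, reflux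
Reagents that add atoms: benzyl bromide, BrCc1ccccc1
Why: Williamson ether synthesis; excess diol limits bis-benzylation, and unreacted catechol is washed out with water.

**Step 2**
Reactants: 2 2-(benzyloxy)phenol
Product: 3 2-(benzyloxy)-4-bromophenol
Conditions: NBS (1.0 equiv), MeCN, −10 to 0 °C
Reagents that add atoms: N-bromosuccinimide, O=C1CCC(=O)N1Br
Why: Electrophilic aromatic bromination; the free OH is the stronger para director, so bromine enters para to OH and meta to OBn.

**Step 3**
Reactants: 3 2-(benzyloxy)-4-bromophenol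
Product: 4 2-(benzyloxy)-4-bromo-1-methoxybenzene
Conditions: MeI, K2CO3, acetone, reflux
Reagents that add atoms: iodomethane, CI
Why: Williamson O-methylation of the only free phenol fixes the isovanillyl pattern (Br para to OMe).

**Step 4**
Reactants: 4 2-(benzyloxy)-4-bromo-1-methoxybenzene
Product: 7 3-(benzyloxy)-4-methoxybenzaldehyde, via aryllithium 5 (not isolated), via lithium hemiaminal alkoxide 6 (not isolated)
Conditions: n-BuLi (1.05 equiv), THF, −78 °C; DMF; then 1 M HCl, 0 °C
Reagents that add atoms: N,N-dimethylformamide, CN(C)C=O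
Why: Bromine–lithium exchange is much faster than benzylic deprotonation at −78 °C, and Bouveault formylation of the aryllithium gives the aldehyde on acidic work-up.

**Step 5**
Reactants: 7 3-(benzyloxy)-4-methoxybenzaldehyde
Product: 8 [3-(benzyloxy)-4-methoxyphenyl]methanol
Conditions: NaBH4, MeOH/THF, 0 °C
Reagents that add atoms: none
Why: Borohydride reduction of an aryl aldehyde; the ethers are inert.

**Step 6**
Reactants: 8 [3-(benzyloxy)-4-methoxyphenyl]methanol
Product: 9 2-(benzyloxy)-4-(bromomethyl)-1-methoxybenzene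
Conditions: PBr3 (0.4 equiv), CH2Cl2, 0 °C; used promptly
Reagents that add atoms: phosphorus tribromide, BrP(Br)Br
Why: The activated benzylic alcohol is displaced by bromide through its phosphite ester at 0 °C without touching the benzyl ether.

### Fragment B: succinate imide 13

**Step 7**
Reactants: 10 succinic anhydride
Product: 11 4-tert-butoxy-4-oxobutanoic acid
Conditions: t-BuOH (3 equiv), DMAP (10 mol %), N-hydroxysuccinimide (30 mol %), Et3N (30 mol %), toluene, reflux
Reagents that add atoms: tert-butanol, CC(C)(C)O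
Why: Nucleophile-catalysed alcoholysis opens the cyclic anhydride once, giving the half ester.

**Step 8**
Reactants: 11 4-tert-butoxy-4-oxobutanoic acid
Product: 13 tert-butyl 4-[(4R)-4-benzyl-2-oxo-1,3-oxazolidin-3-yl]-4-oxobutanoate, via mixed pivalic anhydride 12 (not isolated)
Conditions: PivCl, Et3N, THF, −20 °C; then (R)-4-benzyl-1,3-oxazolidin-2-one, LiCl, −20 °C to rt
Reagents that add atoms: (R)-4-benzyl-1,3-oxazolidin-2-one, O=C1N[C@H](Cc2ccccc2)CO1
Why: N-acylation through the mixed anhydride; the oxazolidinone attacks the unhindered succinyl carbonyl, not the pivaloyl one.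

### Union of A and B, and lactone formation

**Step 9**
Reactants: 13 tert-butyl 4-[(4R)-4-benzyl-2-oxo-1,3-oxazolidin-3-yl]-4-oxobutanoate; 9 2-(benzyloxy)-4-(bromomethyl)-1-methoxybenzene
Product: 15 tert-butyl (3R)-4-[(4R)-4-benzyl-2-oxo-1,3-oxazolidin-3-yl]-3-[3-(benzyloxy)-4-methoxybenzyl]-4-oxobutanoate, via sodium Z-enolate 14 (not isolated)
Conditions: NaN(SiMe3)2 (1.05 equiv), THF, −78 °C; then 9 (1.2 equiv), −78 to −40 °C
Reagents that add atoms: none
Why: Evans asymmetric alkylation; the more acidic imide α-CH2 gives the chelated Z-enolate, and the bromide attacks the face opposite the auxiliary's C4 benzyl group, setting the (3R) centre (the future lactone C4) in high dr.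

**Step 10**
Reactants: 15 tert-butyl (3R)-4-[(4R)-4-benzyl-2-oxo-1,3-oxazolidin-3-yl]-3-[3-(benzyloxy)-4-methoxybenzyl]-4-oxobutanoate
Product: 16 tert-butyl (3R)-4-[3-(benzyloxy)-4-methoxyphenyl]-3-(hydroxymethyl)butanoate
Conditions: LiBH4 (1.1 equiv), MeOH (1.1 equiv), THF, 0 °C
Reagents that add atoms: none
Why: Chemoselective reductive cleavage of the activated imide carbonyl; the hindered tert-butyl ester survives, the stereocentre is not enolisable under these conditions, and the auxiliary is recovered.

**Step 11**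
Reactants: 16 tert-butyl (3R)-4-[3-(benzyloxy)-4-methoxyphenyl]-3-(hydroxymethyl)butanoate
Product: 17 (4R)-4-[3-(benzyloxy)-4-methoxybenzyl]oxolan-2-one
Conditions: p-TsOH·H2O (10 mol %), toluene, 60 °C
Reagents that add atoms: none
Why: Acid-catalysed intramolecular transesterification closes the five-membered lactone with loss of tert-butanol; the stereocentre is not involved.

### Fragment C: 4-(benzyloxy)-3-methoxybenzyl bromide 25

**Step 12**
Reactants: 1 catechol (benzene-1,2-diol)
Product: 18 2-methoxyphenol
Conditions: MeI (1 equiv), catechol (2 equiv), K2CO3, acetone, reflux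
Reagents that add atoms: iodomethane, CI
Why: Williamson mono-methylation; the product is separated from the dimethyl ether by NaOH extraction and from catechol by water washing.

**Step 13**
Reactants: 18 2-methoxyphenol
Product: 19 4-bromo-2-methoxyphenol
Conditions: NBS (1.0 equiv), MeCN, 0 °C
Reagents that add atoms: N-bromosuccinimide, O=C1CCC(=O)N1Br
Why: Electrophilic aromatic bromination para to the free OH, the stronger director, giving the vanillyl pattern.

**Step 14**
Reactants: 19 4-bromo-2-methoxyphenol
Product: 20 1-(benzyloxy)-4-bromo-2-methoxybenzene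
Conditions: BnBr, K2CO3, DMF, rt
Reagents that add atoms: benzyl bromide, BrCc1ccccc1
Why: Williamson O-benzylation protects the phenol for the organolithium and enolate steps.

**Step 15**
Reactants: 20 1-(benzyloxy)-4-bromo-2-methoxybenzene
Product: 23 4-(benzyloxy)-3-methoxybenzaldehyde, via aryllithium 21 (not isolated), via lithium hemiaminal alkoxide 22 (not isolated)
Conditions: n-BuLi (1.05 equiv), THF, −78 °C; DMF; then 1 M HCl, 0 °C
Reagents that add atoms: N,N-dimethylformamide, CN(C)C=O
Why: Bromine–lithium exchange followed by Bouveault formylation, as in step 4.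

**Step 16**
Reactants: 23 4-(benzyloxy)-3-methoxybenzaldehyde
Product: 24 [4-(benzyloxy)-3-methoxyphenyl]methanol
Conditions: NaBH4, MeOH/THF, 0 °C
Reagents that add atoms: none
Why: Borohydride reduction of the aldehyde.

**Step 17**
Reactants: 24 [4-(benzyloxy)-3-methoxyphenyl]methanol
Product: 25 1-(benzyloxy)-4-(bromomethyl)-2-methoxybenzene
Conditions: PBr3 (0.4 equiv), CH2Cl2, 0 °C; used promptly
Reagents that add atoms: phosphorus tribromide, BrP(Br)Br
Why: Benzylic alcohol to bromide through the phosphite ester, as in step 6.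

### Late coupling and deprotection

**Step 18**
Reactants: 17 (4R)-4-[3-(benzyloxy)-4-methoxybenzyl]oxolan-2-one; 25 1-(benzyloxy)-4-(bromomethyl)-2-methoxybenzene
Product: 27 (3R,4R)-4-[3-(benzyloxy)-4-methoxybenzyl]-3-[4-(benzyloxy)-3-methoxybenzyl]oxolan-2-one, via lithium enolate 26 (not isolated)
Conditions: LiN(i-Pr)2 (commercial solution, 1.1 equiv), THF, −78 °C; then 25 (1.1 equiv), DMPU, −78 to −30 °C
Reagents that add atoms: none
Why: Lactone enolate alkylation joins the two halves; the C4 substituent shields its own face of the planar enolate, so the bromide enters anti and gives the trans (3R,4R) product.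

**Step 19**
Reactants: 27 (3R,4R)-4-[3-(benzyloxy)-4-methoxybenzyl]-3-[4-(benzyloxy)-3-methoxybenzyl]oxolan-2-one
Product: 28 (3R,4R)-4-(3-hydroxy-4-methoxybenzyl)-3-(4-hydroxy-3-methoxybenzyl)oxolan-2-one
Conditions: H2 (1 atm), 10% Pd/C, EtOAc/EtOH, rt
Reagents that add atoms: none
Why: Neutral hydrogenolysis cleaves both O-benzyl ethers, while the lactone, the methyl ethers and both stereocentres are untouched.

## Compound list

1 | catechol (benzene-1,2-diol) | Oc1ccccc1O | starting material
2 | 2-(benzyloxy)phenol | Oc1ccccc1OCc1ccccc1 | intermediate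
3 | 2-(benzyloxy)-4-bromophenol | Oc1ccc(Br)cc1OCc1ccccc1 | intermediate
4 | 2-(benzyloxy)-4-bromo-1-methoxybenzene | COc1ccc(Br)cc1OCc1ccccc1 | intermediate
5 | [3-(benzyloxy)-4-methoxyphenyl]lithium | [Li]c1ccc(OC)c(OCc2ccccc2)c1 | intermediate
6 | lithium [3-(benzyloxy)-4-methoxyphenyl](dimethylamino)methanolate | [Li+].[O-]C(N(C)C)c1ccc(OC)c(OCc2ccccc2)c1 | intermediate
7 | 3-(benzyloxy)-4-methoxybenzaldehyde | COc1ccc(C=O)cc1OCc1ccccc1 | intermediate
8 | [3-(benzyloxy)-4-methoxyphenyl]methanol | COc1ccc(CO)cc1OCc1ccccc1 | intermediate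
9 | 2-(benzyloxy)-4-(bromomethyl)-1-methoxybenzene | COc1ccc(CBr)cc1OCc1ccccc1 | intermediate
10 | succinic anhydride (oxolane-2,5-dione) | O=C1CCC(=O)O1 | starting material
11 | 4-tert-butoxy-4-oxobutanoic acid | CC(C)(C)OC(=O)CCC(=O)O | intermediate
12 | 4-tert-butoxy-4-oxobutanoic pivalic anhydride | CC(C)(C)OC(=O)CCC(=O)OC(=O)C(C)(C)C | intermediate
13 | tert-butyl 4-[(4R)-4-benzyl-2-oxo-1,3-oxazolidin-3-yl]-4-oxobutanoate | CC(C)(C)OC(=O)CCC(=O)N1[C@H](Cc2ccccc2)COC1=O | intermediate
14 | sodium (Z)-enolate of 13 | CC(C)(C)OC(=O)C/C=C(\[O-])N1[C@H](Cc2ccccc2)COC1=O.[Na+] | intermediate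
15 | tert-butyl (3R)-4-[(4R)-4-benzyl-2-oxo-1,3-oxazolidin-3-yl]-3-[3-(benzyloxy)-4-methoxybenzyl]-4-oxobutanoate | COc1ccc(C[C@H](CC(=O)OC(C)(C)C)C(=O)N2[C@H](Cc3ccccc3)COC2=O)cc1OCc1ccccc1 | intermediate
16 | tert-butyl (3R)-4-[3-(benzyloxy)-4-methoxyphenyl]-3-(hydroxymethyl)butanoate | COc1ccc(C[C@H](CC(=O)OC(C)(C)C)CO)cc1OCc1ccccc1 | intermediate
17 | (4R)-4-[3-(benzyloxy)-4-methoxybenzyl]oxolan-2-one | COc1ccc(C[C@H]2COC(=O)C2)cc1OCc1ccccc1 | intermediate
18 | 2-methoxyphenol | COc1ccccc1O | intermediate
19 | 4-bromo-2-methoxyphenol | COc1cc(Br)ccc1O | intermediate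
20 | 1-(benzyloxy)-4-bromo-2-methoxybenzene | COc1cc(Br)ccc1OCc1ccccc1 | intermediate
21 | [4-(benzyloxy)-3-methoxyphenyl]lithium | [Li]c1ccc(OCc2ccccc2)c(OC)c1 | intermediate
22 | lithium [4-(benzyloxy)-3-methoxyphenyl](dimethylamino)methanolate | [Li+].[O-]C(N(C)C)c1ccc(OCc2ccccc2)c(OC)c1 | intermediate
23 | 4-(benzyloxy)-3-methoxybenzaldehyde | COc1cc(C=O)ccc1OCc1ccccc1 | intermediate
24 | [4-(benzyloxy)-3-methoxyphenyl]methanol | COc1cc(CO)ccc1OCc1ccccc1 | intermediate
25 | 1-(benzyloxy)-4-(bromomethyl)-2-methoxybenzene | COc1cc(CBr)ccc1OCc1ccccc1 | intermediate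
26 | lithium enolate of 17 | COc1ccc(C[C@H]2COC([O-])=C2)cc1OCc1ccccc1.[Li+] | intermediate
27 | (3R,4R)-4-[3-(benzyloxy)-4-methoxybenzyl]-3-[4-(benzyloxy)-3-methoxybenzyl]oxolan-2-one | COc1ccc(C[C@H]2COC(=O)[C@@H]2Cc2ccc(OCc3ccccc3)c(OC)c2)cc1OCc1ccccc1 | intermediate
28 | (3R,4R)-4-(3-hydroxy-4-methoxybenzyl)-3-(4-hydroxy-3-methoxybenzyl)oxolan-2-one | COc1ccc(C[C@H]2COC(=O)[C@@H]2Cc2ccc(O)c(OC)c2)cc1O | target

## Step count

Total step count: 19.
Longest linear sequence: 11 steps (1–6, 9–11, 18, 19, from catechol). The other branches are 7 steps (7–11, 18, 19) and 8 steps (12–19).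

## Steps most likely to fail, with fallbacks

**Step 9 (Evans alkylation of the succinate imide).** The risks are incomplete or unselective enolisation next to the second ester, and loss of the labile electron-rich bromide 9. The fallback sets the stereocentre by catalytic asymmetric hydrogenation instead. It sets out from aldehyde 7 (with anhydride 10 as the source of the four-carbon unit) and comes back at lactone 17.
- Anhydride 10 is esterified (MeOH, H2SO4 cat., reflux) to dimethyl succinate F1.
- Stobbe condensation of 7 with F1 (KOtBu, t-BuOH, reflux, then HCl) gives (E)-4-[3-(benzyloxy)-4-methoxyphenyl]-3-(methoxycarbonyl)but-3-enoic acid F2.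
- Homogeneous hydrogenation of F2 gives (3R)-4-[3-(benzyloxy)-4-methoxyphenyl]-3-(methoxycarbonyl)butanoic acid F3. Conditions: [Rh(cod)2]BF4 with the Et-DuPHOS enantiomer that delivers the R acid, H2 (5 bar), MeOH, NaOMe (10 mol %). The benzyl ether survives.
- The potassium salt of F3 is reduced at the ester only with Ca(BH4)2 (from CaCl2 and NaBH4, EtOH, 0 °C to rt), and acidification (2 M HCl) closes the ring to 17.

**Step 18 (lactone enolate alkylation).** The risks are bis-alkylation, proton transfer between product and enolate, and decomposition of bromide 25. The fallback replaces the alkylation with an aldol addition and reductive removal of the benzylic oxygen. It sets out from lactone 17 and aldehyde 23 and comes back at target 28, so that 24, 25 and 27 are not needed.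
- Enolate 26 (LiN(i-Pr)2, THF, −78 °C) adds to 23 anti to the C4 substituent. The product is the trans aldol adduct 4-[3-(benzyloxy)-4-methoxybenzyl]-3-{[4-(benzyloxy)-3-methoxyphenyl](hydroxy)methyl}oxolan-2-one F4, with the ring centres as in 27 and the carbinol centre as a mixture of epimers.
- Hydrogenolysis of F4 (H2, 10% Pd/C, AcOH, HClO4 cat., rt) removes the benzylic hydroxyl and both benzyl ethers in one operation, giving 28.

**Step 2 (regioselective bromination of 2).** The risk is bromination ortho to OH or over-bromination, which would corrupt the isovanillyl pattern. The fallback directs bromine para to the methoxy group of an O-acylated guaiacol. It sets out from 2-methoxyphenol 18 and comes back at aryl bromide 4.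
- Acetylation of 18 (Ac2O, pyridine, rt) gives 2-methoxyphenyl acetate F5.
- Bromination (NBS, MeCN, rt to 50 °C) goes para to OMe, because the acetoxy group is the weaker donor, and gives 5-bromo-2-methoxyphenyl acetate F6.
- Methanolysis (K2CO3, MeOH, rt) gives 5-bromo-2-methoxyphenol F7.
- Benzylation of F7 (BnBr, K2CO3, DMF) gives 4.

## Further compounds

F1 | step 9 | dimethyl succinate | COC(=O)CCC(=O)OC
F2 | step 9 | (E)-4-[3-(benzyloxy)-4-methoxyphenyl]-3-(methoxycarbonyl)but-3-enoic acid | COC(=O)/C(CC(=O)O)=C/c1ccc(OC)c(OCc2ccccc2)c1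
F3 | step 9 | (3R)-4-[3-(benzyloxy)-4-methoxyphenyl]-3-(methoxycarbonyl)butanoic acid | COc1ccc(C[C@H](CC(=O)O)C(=O)OC)cc1OCc1ccccc1
F4 | step 18 | 4-[3-(benzyloxy)-4-methoxybenzyl]-3-{[4-(benzyloxy)-3-methoxyphenyl](hydroxy)methyl}oxolan-2-one (trans ring, carbinol epimers) | COc1ccc(C[C@H]2COC(=O)[C@@H]2C(O)c2ccc(OCc3ccccc3)c(OC)c2)cc1OCc1ccccc1
F5 | step 2 | 2-methoxyphenyl acetate | COc1ccccc1OC(C)=O
F6 | step 2 | 5-bromo-2-methoxyphenyl acetate | COc1ccc(Br)cc1OC(C)=O
F7 | step 2 | 5-bromo-2-methoxyphenol | COc1ccc(Br)cc1O
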